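**Plan**

1. Retrosynthesis: the two phenols are unmasked last (both carried as mesylates), C2 is taken back to a lactone carbonyl, and then O1–C2 and C3–C4 of the 3-aryl-dihydrocoumarin are cut together.
2. Enabling feature: on ring A the ether oxygen O1 (on C8a) and the benzylic carbon C4 (on C4a) are ortho neighbours, so O1=C8a–C4a=C4 can be raised as an ortho-quinone methide heterodiene. C3 carries the ring B aryl and C2 can stand at the carboxyl level, so C2–C3 is the C1-ammonium enolate of an arylacetic ester.
3. Forward: ring A precursor 7 in five steps from 2-methoxyresorcinol; ring B ester 17 in six steps from 1,2,4-trimethoxybenzene (flanked OH by ortho-lithiation, side chain by bromination para to OMe and Pd enolate arylation).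
4. The pyran ring arises in step 12 by Michael addition–lactonisation; step 13 reduces the lactone carbonyl to CH2 without opening the ring; step 14 removes both mesylates.
5. Stereochemistry: the single stereocentre C3 (S) is set in step 12 by the chiral isothiourea and is not touched afterwards.

Key step: step 12

Assumption: the sense of induction in step 12 is assigned from the usual model of isothiourea-bound enolates (enolate oxygen syn to sulfur, attack anti to the C2 phenyl group); should lactone 20 prove to be the (R) antipode, the (2S,3R) catalyst is used instead.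

**Route**

Step 1
Reactants: 1 2-methoxybenzene-1,3-diol
Product: 3 2,4-dihydroxy-3-methoxybenzaldehyde, via aryl iminium chloride 2 (not isolated)
Conditions: POCl3, DMF, MeCN, 0 °C → rt; then H2O, 50 °C
Reagents that add atoms: N,N-dimethylformamide CN(C)C=O; water O
Why: Vilsmeier–Haack formylation: the chloroiminium ion attacks the position ortho to one hydroxyl and para to the other (the two such positions are equivalent), and hydrolysis of iminium salt 2 should give the aldehyde.

Step 2
Reactants: 3 2,4-dihydroxy-3-methoxybenzaldehyde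
Product: 4 4-formyl-3-hydroxy-2-methoxyphenyl methanesulfonate
Conditions: MsCl (1.05 equiv), Et3N, CH2Cl2, −20 °C
Reagents that add atoms: methanesulfonyl chloride CS(=O)(=O)Cl
Why: Selective O-sulfonylation: the 2-hydroxyl is tied up in a hydrogen bond to the formyl group, so the free and more acidic 4-hydroxyl should take the one equivalent of MsCl.

Step 3
Reactants: 4 4-formyl-3-hydroxy-2-methoxyphenyl methanesulfonate
Product: 5 3-[(tert-butyldimethylsilyl)oxy]-4-formyl-2-methoxyphenyl methanesulfonate
Conditions: TBSCl, imidazole, DMF, rt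
Reagents that add atoms: tert-butyldimethylsilyl chloride CC(C)(C)[Si](C)(C)Cl
Why: Silyl ether formation on the remaining phenol, which installs the fluoride-labile trigger for the later quinone methide release.

Step 4
Reactants: 5 3-[(tert-butyldimethylsilyl)oxy]-4-formyl-2-methoxyphenyl methanesulfonate
Product: 6 3-[(tert-butyldimethylsilyl)oxy]-4-(hydroxymethyl)-2-methoxyphenyl methanesulfonate
Conditions: NaBH4, THF–MeOH, −20 °C, short reaction time; aq. NH4Cl
Reagents that add atoms: none
Why: Borohydride reduction of the aldehyde; low temperature and short contact are meant to keep the silyl group from migrating to the new benzylic alkoxide, and aryl mesylates are inert to NaBH4.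

Step 5
Reactants: 6 3-[(tert-butyldimethylsilyl)oxy]-4-(hydroxymethyl)-2-methoxyphenyl methanesulfonate
Product: 7 4-(bromomethyl)-3-[(tert-butyldimethylsilyl)oxy]-2-methoxyphenyl methanesulfonate
Conditions: CBr4, PPh3, CH2Cl2, 0 °C
Reagents that add atoms: carbon tetrabromide BrC(Br)(Br)Br
Why: Appel bromination of the benzylic alcohol under neutral conditions that leave the aryl silyl ether and the mesylate alone.

Step 6
Reactants: 8 1,2,4-trimethoxybenzene
Product: 11 2,3,6-trimethoxyphenol, via aryllithium 9 (not isolated), via lithium aryltrimethoxyborate 10 (not isolated)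
Conditions: n-BuLi, TMEDA, THF, 0 °C; B(OMe)3, −78 °C → rt; H2O2, AcOH, 0 °C → rt
Reagents that add atoms: hydrogen peroxide OO
Why: Directed ortho-metalation at the C–H flanked by two methoxy groups (the most acidic, doubly coordinated site), borylation, and peroxide-induced C–B to C–O migration should give the phenol.

Step 7
Reactants: 11 2,3,6-trimethoxyphenol
Product: 12 2,3,6-trimethoxyphenyl methanesulfonate
Conditions: MsCl, Et3N, CH2Cl2, 0 °C
Reagents that add atoms: methanesulfonyl chloride CS(=O)(=O)Cl
Why: Sulfonylation through sulfene, which is insensitive to the two flanking methoxy groups; the mesylate protects the phenol and turns its oxygen from the strongest into the weakest donor of the ring.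

Step 8
Reactants: 12 2,3,6-trimethoxyphenyl methanesulfonate
Product: 13 3-bromo-2,5,6-trimethoxyphenyl methanesulfonate
Conditions: NBS, MeCN, 0 °C → rt
Reagents that add atoms: N-bromosuccinimide O=C1CCC(=O)N1Br
Why: Electrophilic aromatic bromination: the position para to the C2 methoxy and ortho to the C6 methoxy group should be attacked, since the only other free position is para to the deactivating sulfonyloxy group.

Step 9
Reactants: 13 3-bromo-2,5,6-trimethoxyphenyl methanesulfonate; 14 (2-tert-butoxy-2-oxoethyl)zinc bromide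
Product: 15 tert-butyl 2-{2,4,5-trimethoxy-3-[(methylsulfonyl)oxy]phenyl}acetate
Conditions: Pd(dba)2 (2 mol%), P(t-Bu)3 (2 mol%), THF, rt
Reagents that add atoms: none
Why: Palladium-catalysed α-arylation of a zinc ester enolate (Reformatsky-type Negishi coupling), mild enough to leave the aryl mesylate untouched.

Step 10
Reactants: 15 tert-butyl 2-{2,4,5-trimethoxy-3-[(methylsulfonyl)oxy]phenyl}acetate
Product: 16 2-{2,4,5-trimethoxy-3-[(methylsulfonyl)oxy]phenyl}acetic acid
Conditions: TFA, CH2Cl2, rt
Reagents that add atoms: none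
Why: Acidolysis of the tert-butyl ester by loss of 2-methylpropene; the mesylate and the methyl ethers are stable to TFA.

Step 11
Reactants: 16 2-{2,4,5-trimethoxy-3-[(methylsulfonyl)oxy]phenyl}acetic acid
Product: 17 4-nitrophenyl 2-{2,4,5-trimethoxy-3-[(methylsulfonyl)oxy]phenyl}acetate
Conditions: 4-nitrophenol, EDC·HCl, DMAP (cat.), CH2Cl2, 0 °C → rt
Reagents that add atoms: 4-nitrophenol Oc1ccc(cc1)[N+](=O)[O-]
Why: Carbodiimide esterification (Steglich type) to an electron-poor aryl ester that can acylate the isothiourea.

Step 12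
Reactants: 17 4-nitrophenyl 2-{2,4,5-trimethoxy-3-[(methylsulfonyl)oxy]phenyl}acetate; 7 4-(bromomethyl)-3-[(tert-butyldimethylsilyl)oxy]-2-methoxyphenyl methanesulfonate
Product: 20 (3S)-8-methoxy-7-[(methylsulfonyl)oxy]-3-{2,4,5-trimethoxy-3-[(methylsulfonyl)oxy]phenyl}chroman-2-one, via acyl ammonium enolate 18 (not isolated), via ortho-quinone methide 19 (not isolated)
Conditions: (2R,3S)-HyperBTM [(2R,3S)-3-isopropyl-2-phenyl-3,4-dihydro-2H-benzo[4,5]thiazolo[3,2-a]pyrimidine] (10 mol%), CsF, 18-crown-6, THF, −40 → −20 °C, slow addition of 7; cold pH 7 buffer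
Reagents that add atoms: none
Why: The isothiourea is acylated by ester 17 and the acyl ammonium ion is deprotonated to the (Z)-enolate 18, while fluoride removes the silyl group of 7 and the phenoxide expels bromide to give ortho-quinone methide 19; the α-carbon of 18 adds to the exocyclic CH2 of 19 (C3–C4 bond, ring A becomes aromatic again) and the phenoxide so formed attacks the acyl ammonium carbonyl (O1–C2 bond), which sets the catalyst free. The closest known reaction type is the isothiourea-catalysed Michael addition–lactonisation of arylacetic ester enolates with ortho-quinone methides (a formal inverse-demand hetero-[4+2]), joined here to the fluoride-triggered quinone methide release used in carbene-catalysed dihydrocoumarin syntheses. The one new ring, the dihydropyranone, closes in the lactonisation as a 6-exo-trig acyl substitution. C3 is the only new stereocentre and is set in the C–C bond formation by the catalyst: in 18 the enolate oxygen lies syn to sulfur (1,5 O···S contact), the C2 phenyl group of the (2R,3S) catalyst stands pseudoaxial over one face, and 19 is taken up on the other face to give (S). The step needs enantiofacial control, C- rather than O-alkylation of the enolate, and capture of 19 before it oligomerises or meets an achiral enolate; the unhindered CH2 terminus and the aromatisation energy of 19 favour fast C-attack, slow addition of 7 keeps 19 scarce next to preformed 18, and cold buffered work-up guards the acidic C3–H of the α-aryl lactone.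

Step 13
Reactants: 20 (3S)-8-methoxy-7-[(methylsulfonyl)oxy]-3-{2,4,5-trimethoxy-3-[(methylsulfonyl)oxy]phenyl}chroman-2-one
Product: 22 (3S)-8-methoxy-3-{2,4,5-trimethoxy-3-[(methylsulfonyl)oxy]phenyl}chroman-7-yl methanesulfonate, via lactol 21 (not isolated)
Conditions: DIBAL-H (1.1 equiv), CH2Cl2, −78 °C; then Et3SiH, BF3·OEt2, −78 → −30 °C
Reagents that add atoms: none
Why: Lactone-to-cyclic-ether reduction with the ring kept closed: DIBAL-H adds once to give the aluminium hemiacetal of 21, BF3·OEt2 ionises it to the cyclic oxocarbenium ion and Et3SiH delivers hydride to C2 (ionic hydrogenation), so the O1–C2 bond made in step 12 stays and C3 is not touched.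

Step 14
Reactants: 22 (3S)-8-methoxy-3-{2,4,5-trimethoxy-3-[(methylsulfonyl)oxy]phenyl}chroman-7-yl methanesulfonate
Product: 23 (3S)-3-(3-hydroxy-2,4,5-trimethoxyphenyl)-8-methoxychroman-7-ol
Conditions: LDA (6 equiv), THF, −78 → 0 °C; aq. NH4Cl
Reagents that add atoms: none
Why: Base-induced cleavage of aryl mesylates: LDA deprotonates each S-methyl group and sulfene is expelled, leaving the two phenoxides, while no C–H of the chroman is acidic enough to react, so C3 keeps its configuration.

**Compound list**

1 | 2-methoxybenzene-1,3-diol (2-methoxyresorcinol) | COc1c(O)cccc1O | starting material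
2 | N-[(2,4-dihydroxy-3-methoxyphenyl)methylidene]-N-methylmethanaminium chloride | C[N+](C)=Cc1ccc(O)c(OC)c1O.[Cl-] | intermediate
3 | 2,4-dihydroxy-3-methoxybenzaldehyde | O=Cc1ccc(O)c(OC)c1O | intermediate
4 | 4-formyl-3-hydroxy-2-methoxyphenyl methanesulfonate | CS(=O)(=O)Oc1ccc(C=O)c(O)c1OC | intermediate
5 | 3-[(tert-butyldimethylsilyl)oxy]-4-formyl-2-methoxyphenyl methanesulfonate | CS(=O)(=O)Oc1ccc(C=O)c(O[Si](C)(C)C(C)(C)C)c1OC | intermediate
6 | 3-[(tert-butyldimethylsilyl)oxy]-4-(hydroxymethyl)-2-methoxyphenyl methanesulfonate | CS(=O)(=O)Oc1ccc(CO)c(O[Si](C)(C)C(C)(C)C)c1OC | intermediate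
7 | 4-(bromomethyl)-3-[(tert-butyldimethylsilyl)oxy]-2-methoxyphenyl methanesulfonate | CS(=O)(=O)Oc1ccc(CBr)c(O[Si](C)(C)C(C)(C)C)c1OC | intermediate
8 | 1,2,4-trimethoxybenzene | COc1ccc(OC)c(OC)c1 | starting material
9 | (2,3,6-trimethoxyphenyl)lithium | [Li]c1c(OC)ccc(OC)c1OC | intermediate
10 | lithium trimethoxy(2,3,6-trimethoxyphenyl)borate | [Li+].CO[B-](OC)(OC)c1c(OC)ccc(OC)c1OC | intermediate
11 | 2,3,6-trimethoxyphenol | Oc1c(OC)ccc(OC)c1OC | intermediate
12 | 2,3,6-trimethoxyphenyl methanesulfonate | CS(=O)(=O)Oc1c(OC)ccc(OC)c1OC | intermediate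
13 | 3-bromo-2,5,6-trimethoxyphenyl methanesulfonate | CS(=O)(=O)Oc1c(OC)c(Br)cc(OC)c1OC | intermediate
14 | (2-tert-butoxy-2-oxoethyl)zinc bromide (Reformatsky reagent, sold as an ether solution) | CC(C)(C)OC(=O)C[Zn]Br | starting material
15 | tert-butyl 2-{2,4,5-trimethoxy-3-[(methylsulfonyl)oxy]phenyl}acetate | CC(C)(C)OC(=O)Cc1cc(OC)c(OC)c(OS(C)(=O)=O)c1OC | intermediate
16 | 2-{2,4,5-trimethoxy-3-[(methylsulfonyl)oxy]phenyl}acetic acid | OC(=O)Cc1cc(OC)c(OC)c(OS(C)(=O)=O)c1OC | intermediate
17 | 4-nitrophenyl 2-{2,4,5-trimethoxy-3-[(methylsulfonyl)oxy]phenyl}acetate | O=C(Cc1cc(OC)c(OC)c(OS(C)(=O)=O)c1OC)Oc1ccc(cc1)[N+](=O)[O-] | intermediate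
18 | (Z)-enolate of the N-arylacetyl (2R,3S)-isothiouronium ion (catalyst-bound C1-ammonium enolate) | CC(C)[C@H]1CN2c3ccccc3SC2=[N+](/C([O-])=C/c2cc(OC)c(OC)c(OS(C)(=O)=O)c2OC)[C@H]1c1ccccc1 | intermediate
19 | 2-methoxy-4-methylidene-3-oxocyclohexa-1,5-dien-1-yl methanesulfonate (ortho-quinone methide of ring A) | C=C1C=CC(OS(C)(=O)=O)=C(OC)C1=O | intermediate
20 | (3S)-8-methoxy-7-[(methylsulfonyl)oxy]-3-{2,4,5-trimethoxy-3-[(methylsulfonyl)oxy]phenyl}chroman-2-one | COc1cc([C@H]2C(=O)Oc3c(ccc(OS(C)(=O)=O)c3OC)C2)c(OC)c(OS(C)(=O)=O)c1OC | intermediate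
21 | (3S)-2-hydroxy-8-methoxy-3-{2,4,5-trimethoxy-3-[(methylsulfonyl)oxy]phenyl}chroman-7-yl methanesulfonate (lactol, present as its diisobutylaluminium alkoxide, both C2 epimers) | COc1cc([C@H]2C(O)Oc3c(ccc(OS(C)(=O)=O)c3OC)C2)c(OC)c(OS(C)(=O)=O)c1OC | intermediate
22 | (3S)-8-methoxy-3-{2,4,5-trimethoxy-3-[(methylsulfonyl)oxy]phenyl}chroman-7-yl methanesulfonate | COc1cc([C@H]2COc3c(ccc(OS(C)(=O)=O)c3OC)C2)c(OC)c(OS(C)(=O)=O)c1OC | intermediate
23 | (3S)-3-(3-hydroxy-2,4,5-trimethoxyphenyl)-8-methoxychroman-7-ol | COc1cc([C@H]2COc3c(ccc(O)c3OC)C2)c(OC)c(O)c1OC | target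

**Summary**

Total step count: 14. Longest linear sequence: 9 steps (steps 6 to 14); the ring A arm (steps 1 to 5) joins at step 12.

Steps most likely to fail:

1. Step 12. Enantiopurity may be lost through poor facial selectivity or through base-mediated enolisation of the α-aryl lactone, and the quinone methide may oligomerise before it is captured. The fallback sets out from acid 16 and bromide 7 and uses an Evans oxazolidinone alkylation. Acid 16 is coupled (DCC, DMAP) with (S)-4-benzyloxazolidin-2-one to give the N-acyl oxazolidinone F1. Its sodium (Z)-enolate (NaHMDS, 1.0 equiv, THF, −78 °C) should be alkylated by 7 on the face away from the benzyl group to give the alkylated imide F2. Buffered fluoride (TBAF, AcOH) then frees the phenol, which closes onto the exocyclic imide carbonyl with loss of the auxiliary, and the route is rejoined at lactone 20. In this fallback the C3–C4 and O1–C2 bonds are made in separate operations.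

2. Step 13. The oxocarbenium ion may lose the C3 proton to give the 3-aryl-4H-chromene, whose re-reduction would erase the configuration, or the hemiacetal may open and be reduced further. The fallback sets out from lactone 20. LiBH4 (THF, 0 °C) reduces it to the phenol–primary alcohol F3 without enolisation, and intramolecular Mitsunobu etherification (PPh3, DIAD, THF, high dilution) closes the ring by SN2 at the primary carbon. The route is rejoined at chroman 22; the O1–C2 bond is then re-formed in this closure.

3. Step 4. The silyl group may migrate from the phenolic oxygen to the benzylic alkoxide during hydride reduction and be lost on work-up. The fallback sets out from hydroxy aldehyde 4. NaBH4 reduces it to the salicyl alcohol F4 and both hydroxyls are silylated (TBSCl, imidazole, DMF) to give the bis-silyl ether F5. Ph3PBr2 (CH2Cl2, rt) then converts only the benzylic silyl ether into the bromide, aryl silyl ethers being inert to it, and the route is rejoined at bromide 7.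

**Further compounds**

F1 | step 12 | (S)-4-benzyl-3-(2-{2,4,5-trimethoxy-3-[(methylsulfonyl)oxy]phenyl}acetyl)oxazolidin-2-one | O=C1OC[C@H](Cc2ccccc2)N1C(=O)Cc1cc(OC)c(OC)c(OS(C)(=O)=O)c1OC
F2 | step 12 | (S)-4-benzyl-3-[(2S)-3-{2-[(tert-butyldimethylsilyl)oxy]-3-methoxy-4-[(methylsulfonyl)oxy]phenyl}-2-{2,4,5-trimethoxy-3-[(methylsulfonyl)oxy]phenyl}propanoyl]oxazolidin-2-one | O=C1OC[C@H](Cc2ccccc2)N1C(=O)[C@@H](Cc1ccc(OS(C)(=O)=O)c(OC)c1O[Si](C)(C)C(C)(C)C)c1cc(OC)c(OC)c(OS(C)(=O)=O)c1OC
F3 | step 13 | 3-hydroxy-4-[(2S)-3-hydroxy-2-{2,4,5-trimethoxy-3-[(methylsulfonyl)oxy]phenyl}propyl]-2-methoxyphenyl methanesulfonate | COc1cc([C@H](Cc2ccc(OS(C)(=O)=O)c(OC)c2O)CO)c(OC)c(OS(C)(=O)=O)c1OC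
F4 | step 4 | 3-hydroxy-4-(hydroxymethyl)-2-methoxyphenyl methanesulfonate | CS(=O)(=O)Oc1ccc(CO)c(O)c1OC
F5 | step 4 | 3-[(tert-butyldimethylsilyl)oxy]-4-{[(tert-butyldimethylsilyl)oxy]methyl}-2-methoxyphenyl methanesulfonate | CS(=O)(=O)Oc1ccc(CO[Si](C)(C)C(C)(C)C)c(O[Si](C)(C)C(C)(C)C)c1OC
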